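**Strategy.** The route rests on cutting the C3–C4 bond of ring C (the pyranone ring). There the C4 carbonyl sits on ring A, and C3 carries OH, the ring B aryl and the C2 methylene bound to O1. This α-ketol is what a crossed benzoin union of a salicylaldehyde carbonyl with a tethered aryl ketone leaves behind. A carbene-catalysed enantioselective aldehyde–ketone benzoin cyclisation therefore closes ring C, installs the C4 ketone and sets the C3 tertiary carbinol in one operation. Its precursor is a MOM-protected 2-(aroylmethoxy)benzaldehyde, made by O-alkylating a ring A salicylaldehyde with a prenylated ring B phenacyl bromide.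

Key step: step 7

Remark on the chemistry: which antipode of the aminoindanol-derived triazolium salt leads to the (3S) product is not predicted here; both antipodes are accessible, and the correct one is to be fixed by one test cyclisation with assignment of the product configuration.

**Step 1**
Reactants: 1 1-(2,3-dihydroxy-4-methoxyphenyl)ethanone
Product: 2 1-(5-bromo-2,3-dihydroxy-4-methoxyphenyl)ethanone
Conditions: Br2 (1.0 equiv), NaOAc, AcOH, 15–20 °C
Reagents that add atoms: bromine, BrBr
Why: Electrophilic aromatic bromination should go to C5, the only free position that is para to the 2-hydroxyl, ortho to the methoxy group and meta to the acetyl group, while the acyl-deactivated catechol should resist oxidation in the buffered medium.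

**Step 2**
Reactants: 2 1-(5-bromo-2,3-dihydroxy-4-methoxyphenyl)ethanone
Product: 3 1-[5-bromo-4-methoxy-2,3-bis(methoxymethoxy)phenyl]ethanone
Conditions: NaH (2.4 equiv), MOMCl (2.6 equiv), DMF, 0 °C to rt
Reagents that add atoms: chloromethyl methyl ether, COCCl
Why: Williamson-type O-alkylation of both sodium phenoxides (MOM protection) should mask the catechol, the strong base being needed to break the hydrogen bond between the 2-hydroxyl and the acetyl group.

**Step 3**
Reactants: 3 1-[5-bromo-4-methoxy-2,3-bis(methoxymethoxy)phenyl]ethanone; 4 tributyl(3-methylbut-2-en-1-yl)stannane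
Product: 5 1-[4-methoxy-2,3-bis(methoxymethoxy)-5-(3-methylbut-2-en-1-yl)phenyl]ethanone
Conditions: Pd(PPh3)4 (5 mol %), DMF, 95 °C, argon
Reagents that add atoms: tributyl(3-methylbut-2-en-1-yl)stannane, CCCC[Sn](CCCC)(CCCC)CC=C(C)C
Why: Stille cross-coupling under zerovalent palladium catalysis should give the linear prenyl arene because the aryl–allyl bond forms at the unhindered CH2 terminus of the allylpalladium intermediate, and the ketone and MOM acetals are inert under these neutral conditions.

**Step 4**
Reactants: 5 1-[4-methoxy-2,3-bis(methoxymethoxy)-5-(3-methylbut-2-en-1-yl)phenyl]ethanone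
Product: 7 2-bromo-1-[4-methoxy-2,3-bis(methoxymethoxy)-5-(3-methylbut-2-en-1-yl)phenyl]ethanone, via trimethylsilyl enol ether 6 (not isolated)
Conditions: LiN(SiMe3)2, THF, −78 °C; Me3SiCl, −78 to 0 °C; then NBS, THF, −78 °C; aq. NaHCO3 work-up
Reagents that add atoms: N-bromosuccinimide, O=C1CCC(=O)N1Br (bromine of 7); chlorotrimethylsilane, C[Si](C)(C)Cl (silyl group of intermediate 6 only)
Why: α-Bromination of a ketone through its silyl enol ether should be selective because the enol silane is far more nucleophilic towards N-bromosuccinimide at −78 °C than the prenyl alkene or the arene, and the amide base/silyl chloride pair avoids the Lewis or Brønsted acids that would endanger the MOM acetals.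

**Step 5**
Reactants: 8 2,4-dihydroxybenzaldehyde
Product: 9 2-hydroxy-4-(methoxymethoxy)benzaldehyde
Conditions: MOMCl (1.05 equiv), K2CO3, acetone, 0 °C to rt
Reagents that add atoms: chloromethyl methyl ether, COCCl
Why: Williamson etherification (MOM protection) should take place at the 4-hydroxyl because the 2-hydroxyl is held in a hydrogen bond to the aldehyde and is much less nucleophilic under mild carbonate conditions.

**Step 6**
Reactants: 7 2-bromo-1-[4-methoxy-2,3-bis(methoxymethoxy)-5-(3-methylbut-2-en-1-yl)phenyl]ethanone; 9 2-hydroxy-4-(methoxymethoxy)benzaldehyde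
Product: 10 2-{2-[4-methoxy-2,3-bis(methoxymethoxy)-5-(3-methylbut-2-en-1-yl)phenyl]-2-oxoethoxy}-4-(methoxymethoxy)benzaldehyde
Conditions: K2CO3 (1.2 equiv), acetone, rt; product used without storage
Reagents that add atoms: none
Why: Williamson ether synthesis (SN2 displacement of the activated phenacyl bromide by the potassium phenoxide) should be fast at room temperature, which avoids the heat and strong base that would trigger Rap–Stoermer aldol condensation to a 2-aroylbenzofuran.

**Step 7**
Reactants: 10 2-{2-[4-methoxy-2,3-bis(methoxymethoxy)-5-(3-methylbut-2-en-1-yl)phenyl]-2-oxoethoxy}-4-(methoxymethoxy)benzaldehyde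
Product: 11 (3S)-3-hydroxy-3-[4-methoxy-2,3-bis(methoxymethoxy)-5-(3-methylbut-2-en-1-yl)phenyl]-7-(methoxymethoxy)-2,3-dihydro-4H-chromen-4-one
Conditions: (5aS,10bR)- or (5aR,10bS)-2-(pentafluorophenyl)-5a,10b-dihydro-4H,6H-indeno[2,1-b][1,2,4]triazolo[4,3-d][1,4]oxazin-2-ium tetrafluoroborate, C18H11BF9N3O (the antipode that gives 3S, 10 mol %), Et3N (8 mol %), toluene, 25 °C, argon; quenched at full conversion
Reagents that add atoms: none
Why: The triazolylidene freed by the amine adds to the aldehyde of 10, proton transfer gives the Breslow intermediate, its nucleophilic carbon attacks the tethered ketone, and collapse of the adduct expels the carbene and leaves the C3 hydroxyl next to the C4 ketone. The closest known reaction type is the enantioselective carbene-catalysed intramolecular crossed aldehyde–ketone benzoin cyclisation of 2-(2-oxoalkoxy)benzaldehydes to 3-hydroxychroman-4-ones. Ring C is closed in a 6-exo-trig mode by forming the C3–C4 bond. The C3 stereocentre is controlled by the rigid aminoindanol backbone of the catalyst, which shields one face of the Breslow intermediate so that the ketone, with its aryl and CH2O groups differentiated, is attacked on one face only. The step needs chemoselectivity for cyclisation over homo-benzoin and over base-induced aldol condensation; this is secured by the ketone being unable to act as acyl donor, by the short O–CH2 tether, by the low electrophilicity of the para-alkoxy aldehyde, and by keeping the weak base below the catalyst loading.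

**Step 8**
Reactants: 11 (3S)-3-hydroxy-3-[4-methoxy-2,3-bis(methoxymethoxy)-5-(3-methylbut-2-en-1-yl)phenyl]-7-(methoxymethoxy)-2,3-dihydro-4H-chromen-4-one
Product: 12 (3S)-3-[2,3-dihydroxy-4-methoxy-5-(3-methylbut-2-en-1-yl)phenyl]-3,7-dihydroxy-2,3-dihydro-4H-chromen-4-one
Conditions: 3 M aq. HCl, MeOH (degassed), 40 °C, argon; stopped at full conversion
Reagents that add atoms: none
Why: Acid-catalysed acetal cleavage (transacetalisation of the three MOM ethers to methanol) should free the phenols, while the prenyl group, flanked by OMe and H and so lacking an ortho hydroxyl, cannot close to a chroman, and the C3 carbinol, deactivated towards ionisation by the adjacent carbonyl and having no α-hydrogen, should keep its configuration.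

**Compound list**
1 | 1-(2,3-dihydroxy-4-methoxyphenyl)ethanone | CC(=O)c1ccc(OC)c(O)c1O | starting material
2 | 1-(5-bromo-2,3-dihydroxy-4-methoxyphenyl)ethanone | CC(=O)c1cc(Br)c(OC)c(O)c1O | intermediate
3 | 1-[5-bromo-4-methoxy-2,3-bis(methoxymethoxy)phenyl]ethanone | CC(=O)c1cc(Br)c(OC)c(OCOC)c1OCOC | intermediate
4 | tributyl(3-methylbut-2-en-1-yl)stannane | CCCC[Sn](CCCC)(CCCC)CC=C(C)C | starting material
5 | 1-[4-methoxy-2,3-bis(methoxymethoxy)-5-(3-methylbut-2-en-1-yl)phenyl]ethanone | CC(=O)c1cc(CC=C(C)C)c(OC)c(OCOC)c1OCOC | intermediate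
6 | trimethylsilyl enol ether of 5, ({1-[4-methoxy-2,3-bis(methoxymethoxy)-5-(3-methylbut-2-en-1-yl)phenyl]ethenyl}oxy)trimethylsilane | C=C(O[Si](C)(C)C)c1cc(CC=C(C)C)c(OC)c(OCOC)c1OCOC | intermediate
7 | 2-bromo-1-[4-methoxy-2,3-bis(methoxymethoxy)-5-(3-methylbut-2-en-1-yl)phenyl]ethanone | BrCC(=O)c1cc(CC=C(C)C)c(OC)c(OCOC)c1OCOC | intermediate
8 | 2,4-dihydroxybenzaldehyde | O=Cc1ccc(O)cc1O | starting material
9 | 2-hydroxy-4-(methoxymethoxy)benzaldehyde | O=Cc1ccc(OCOC)cc1O | intermediate
10 | 2-{2-[4-methoxy-2,3-bis(methoxymethoxy)-5-(3-methylbut-2-en-1-yl)phenyl]-2-oxoethoxy}-4-(methoxymethoxy)benzaldehyde | O=Cc1ccc(OCOC)cc1OCC(=O)c1cc(CC=C(C)C)c(OC)c(OCOC)c1OCOC | intermediate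
11 | (3S)-3-hydroxy-3-[4-methoxy-2,3-bis(methoxymethoxy)-5-(3-methylbut-2-en-1-yl)phenyl]-7-(methoxymethoxy)-2,3-dihydro-4H-chromen-4-one | COc1c(CC=C(C)C)cc([C@]2(O)COc3cc(OCOC)ccc3C2=O)c(OCOC)c1OCOC | intermediate
12 | (3S)-3-[2,3-dihydroxy-4-methoxy-5-(3-methylbut-2-en-1-yl)phenyl]-3,7-dihydroxy-2,3-dihydro-4H-chromen-4-one | COc1c(CC=C(C)C)cc([C@]2(O)COc3cc(O)ccc3C2=O)c(O)c1O | target

**Step count.** Total: 8 steps. Longest linear sequence: 7 steps (steps 1, 2, 3, 4, 6, 7, 8); step 5 is a one-step side branch.

**Steps most likely to fail**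

Step 7. The Breslow intermediate may add only slowly to the hindered, electron-rich, ortho-oxygenated aryl ketone, and facial discrimination at that ketone may be poor; base-induced aldol condensation would then gain ground. The fallback moves stereocontrol from the catalyst to a separation. It sets out from 10, which is cyclised with the small achiral carbene generated from 3-benzyl-5-(2-hydroxyethyl)-4-methylthiazol-3-ium chloride and sub-stoichiometric DBU in t-BuOH at 40 °C. This known thiazolium-catalysed aldehyde–ketone benzoin cyclisation should give the racemic tris-MOM 3-hydroxyisoflavanone F1. Preparative HPLC on an amylose tris(3,5-dimethylphenylcarbamate) phase would then separate the (3S)-enantiomer from the (3R)-enantiomer F2. The route is rejoined at 11.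

Step 4. The brominating agent may be consumed by competing bromonium formation or allylic bromination at the prenyl alkene instead of reacting only at the enol silane. The fallback removes the alkene from the bromination by installing the prenyl group last. It sets out from 3, which is converted in the same way (LiN(SiMe3)2, Me3SiCl, then NBS) through the trimethylsilyl enol ether of 3 F3 into 2-bromo-1-[5-bromo-4-methoxy-2,3-bis(methoxymethoxy)phenyl]ethanone F4. Alkylation of 9 with it (K2CO3, acetone, rt) should give the bromo keto-aldehyde 2-{2-[5-bromo-4-methoxy-2,3-bis(methoxymethoxy)phenyl]-2-oxoethoxy}-4-(methoxymethoxy)benzaldehyde F5. Stille coupling of this aryl bromide with 4 (Pd(PPh3)4, DMF, 95 °C) then rejoins the route at 10.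

Step 3. Allylic transposition during transmetalation and reductive elimination may deliver the reverse-prenyl (1,1-dimethylallyl) isomer alongside the linear one, and protodestannylation may erode conversion. The fallback builds the prenyl group in two stages with no regiochemical ambiguity. It sets out from 3, which undergoes Stille coupling with allyltributylstannane (Pd(PPh3)4, DMF, 95 °C) to give the allyl arene 1-[4-methoxy-2,3-bis(methoxymethoxy)-5-(prop-2-en-1-yl)phenyl]ethanone F6. Olefin cross-metathesis with excess 2-methylbut-2-ene then follows, using the second-generation Grubbs catalyst [1,3-bis(2,4,6-trimethylphenyl)imidazolidin-2-ylidene]dichloro(benzylidene)(tricyclohexylphosphine)ruthenium in CH2Cl2 at 40 °C. The route is rejoined at 5.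

**Further compounds**
F1 | step 7 | racemic 3-hydroxy-3-[4-methoxy-2,3-bis(methoxymethoxy)-5-(3-methylbut-2-en-1-yl)phenyl]-7-(methoxymethoxy)-2,3-dihydro-4H-chromen-4-one | COc1c(CC=C(C)C)cc(C2(O)COc3cc(OCOC)ccc3C2=O)c(OCOC)c1OCOC
F2 | step 7 | (3R)-3-hydroxy-3-[4-methoxy-2,3-bis(methoxymethoxy)-5-(3-methylbut-2-en-1-yl)phenyl]-7-(methoxymethoxy)-2,3-dihydro-4H-chromen-4-one | COc1c(CC=C(C)C)cc([C@@]2(O)COc3cc(OCOC)ccc3C2=O)c(OCOC)c1OCOC
F3 | step 4 | trimethylsilyl enol ether of 3, ({1-[5-bromo-4-methoxy-2,3-bis(methoxymethoxy)phenyl]ethenyl}oxy)trimethylsilane | C=C(O[Si](C)(C)C)c1cc(Br)c(OC)c(OCOC)c1OCOC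
F4 | step 4 | 2-bromo-1-[5-bromo-4-methoxy-2,3-bis(methoxymethoxy)phenyl]ethanone | BrCC(=O)c1cc(Br)c(OC)c(OCOC)c1OCOC
F5 | step 4 | 2-{2-[5-bromo-4-methoxy-2,3-bis(methoxymethoxy)phenyl]-2-oxoethoxy}-4-(methoxymethoxy)benzaldehyde | O=Cc1ccc(OCOC)cc1OCC(=O)c1cc(Br)c(OC)c(OCOC)c1OCOC
F6 | step 3 | 1-[4-methoxy-2,3-bis(methoxymethoxy)-5-(prop-2-en-1-yl)phenyl]ethanone | CC(=O)c1cc(CC=C)c(OC)c(OCOC)c1OCOC
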